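**Plan**

- Retrosynthesis: cleave the C6 trienoate ester, take C12 back to a methyl group and C6 to a ketone, then cut ring A at C4–C5 and at C1–C10.
- What remains is ring B alone, and it has a mirror plane through C6 and C9 (C5/C7, C10/C8 and the C10 methyl/C12 are pairwise equivalent). It is an achiral 4-oxy-4-carboxy-3,5-dimethylcyclohexa-2,5-dienone, reached by Birch dearomatisation of 2,6-dimethylbenzoic acid.
- Forward: ring B is made first as this dienone. A catalytic enantioselective conjugate addition then forms C1–C10 and breaks the symmetry, so C9 and C10 are set together. An SN1 α-tert-alkylation of the resulting silyl dienol ether closes ring A through C4–C5.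
- Stereochemistry: C10 and C9 come from the chiral Cu catalyst (choice of enantiotopic enone arm) and the face of the quinol (attack syn to O9). C5 is set by equilibration next to the C6 ketone (trans-decalin). C6 is set by α-face hydride delivery, since the β-face is covered by the C10 and C4β methyl groups.
- End game: SeO2 oxidation of C12 to the aldehyde, acylation of the 6β-OH with the trienoyl chloride, Pd(0) removal of the allyl ester.

Key step: step 7

Remarks
- Drimane numbering is used throughout: C1–C10 form the decalin, C11 is on C9, C12 is on C8.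
- The target is taken as the open hydroxy acid/aldehyde as drawn; it may equilibrate with its 12-hydroxy-11,12-lactol tautomer.
- 2,6-Dimethylbenzoic acid, 2-methylpent-4-en-2-ol and (2E,4E,6E)-octa-2,4,6-trienoic acid are taken as commercially available.

**Route**

Step 1
Reactants: 1 2,6-dimethylbenzoic acid
Product: 2 2,6-dimethylcyclohexa-2,5-diene-1-carboxylic acid
Conditions: Li, NH3(l)/THF, −78 °C; NH4Cl, then aq. HCl to pH 3
Reagents that add atoms: none
Why: Birch reduction of a benzoic acid protonates the ipso and para carbons, so the two methyl-bearing carbons stay sp2 and the 1,4-dihydro acid should result.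

Step 2
Reactants: 2 2,6-dimethylcyclohexa-2,5-diene-1-carboxylic acid
Product: 3 allyl 2,6-dimethylcyclohexa-2,5-diene-1-carboxylate
Conditions: allyl bromide, KHCO3, DMF, rt
Reagents that add atoms: allyl bromide, C=CCBr
Why: Carboxylate O-alkylation (SN2) under weakly basic conditions should not conjugate the skipped diene, and the allyl ester can later be removed with Pd(0) without touching the trienoate.

Step 3
Reactants: 3 allyl 2,6-dimethylcyclohexa-2,5-diene-1-carboxylate
Product: 5 allyl 1-hydroxy-2,6-dimethylcyclohexa-2,5-diene-1-carboxylate, via potassium (allyloxy)(2,6-dimethylcyclohexa-2,5-dien-1-ylidene)methanolate 4 (not isolated)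
Conditions: KHMDS, THF, −78 °C; then 3-phenyl-2-(phenylsulfonyl)oxaziridine; NH4Cl
Reagents that add atoms: 3-phenyl-2-(phenylsulfonyl)oxaziridine, O=S(=O)(c1ccccc1)N1OC1c1ccccc1
Why: Enolate α-hydroxylation with an N-sulfonyloxaziridine; the cross-conjugated ester enolate should react at the α-carbon, as Birch enolates do in reductive alkylation, to give the tertiary α-hydroxy ester.

Step 4
Reactants: 5 allyl 1-hydroxy-2,6-dimethylcyclohexa-2,5-diene-1-carboxylate
Product: 6 allyl 2,6-dimethyl-1-[(trimethylsilyl)oxy]cyclohexa-2,5-diene-1-carboxylate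
Conditions: Me3SiOTf, 2,6-lutidine, CH2Cl2, −78 → 0 °C
Reagents that add atoms: trimethylsilyl trifluoromethanesulfonate, C[Si](C)(C)OS(=O)(=O)C(F)(F)F
Why: Silylation of the hindered tertiary alcohol removes the acidic OH before the organometallic step and gives a small, acid-labile group on O9.

Step 5
Reactants: 6 allyl 2,6-dimethyl-1-[(trimethylsilyl)oxy]cyclohexa-2,5-diene-1-carboxylate
Product: 7 allyl 2,6-dimethyl-4-oxo-1-[(trimethylsilyl)oxy]cyclohexa-2,5-diene-1-carboxylate
Conditions: t-BuOOH (decane), Rh2(cap)4 (1 mol %), K2CO3, CH2Cl2, rt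
Reagents that add atoms: tert-butyl hydroperoxide, CC(C)(C)OO
Why: Bis-allylic C–H oxidation (tert-butylperoxyl radical chain) should convert the only doubly allylic CH2 into the ketone; C1 is quaternary, so the ring cannot aromatise and the Cs-symmetric 2,5-cyclohexadienone results.

Step 6
Reactants: 8 2-methylpent-4-en-2-ol
Product: 9 4-chloro-4-methylpent-1-ene
Conditions: conc. aq. HCl, 0 °C → rt
Reagents that add atoms: hydrogen chloride, Cl
Why: SN1 substitution of the tertiary alcohol by chloride gives the tertiary chloride that later serves as the latent C4 cation, while cold aqueous HCl should leave the terminal alkene alone.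

Step 7
Reactants: 7 allyl 2,6-dimethyl-4-oxo-1-[(trimethylsilyl)oxy]cyclohexa-2,5-diene-1-carboxylate; 9 4-chloro-4-methylpent-1-ene
Product: 11 allyl (1R,6S)-6-(4-chloro-4-methylpentyl)-2,6-dimethyl-1,4-bis[(trimethylsilyl)oxy]cyclohexa-2,4-diene-1-carboxylate (ring C1 = C9, ring C6 = C10; 1-OSiMe3 and the new side chain cis), via chlorobis(cyclopentadienyl)(4-chloro-4-methylpentyl)zirconium 10 (not isolated)
Conditions: 9 (slight excess), Cp2Zr(H)Cl, CH2Cl2, rt; then CuNTf2 (10 mol %, preformed from CuCl/AgNTf2 and filtered), chiral BINOL-derived phosphoramidite L* (11 mol %), 7, Me3SiCl, Et2O, 0 °C → rt; non-aqueous work-up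
Reagents that add atoms: chlorotrimethylsilane, C[Si](C)(C)Cl
Why: Proposed new method: hydrozirconation of 9 gives the primary alkylzirconocene 10, which transmetallates to a chiral phosphoramidite–Cu(I) centre; π-complexation of the alkylcopper to one enone arm of the Cs-symmetric dienone 7, C1–C10 bond formation at the β-carbon through a Cu(III) intermediate and silylation of the enolate by Me3SiCl give the C5=C6 silyl enol ether, which also switches off the second enone arm. The closest known reactions are the Cu/phosphoramidite-catalysed asymmetric conjugate addition of alkylzirconocenes to 3-methylcyclohex-2-enones (quaternary β-carbon) and the Cu-catalysed desymmetrising conjugate additions of organozinc reagents to 4-alkoxy-4-alkylcyclohexa-2,5-dienones; what is new is their combination on a 3,5-dimethylated quinol carboxylate whose β-carbon is flanked by a fully substituted carbon. No ring is closed in this step (ring A is closed in step 8). C10 is set by the catalyst, which selects one of the two enantiotopic β-carbons (the ligand enantiomer is to be matched to 10S), and C9 becomes stereogenic in the same event, its configuration relative to C10 being fixed by the face of attack. The step needs 1,4- rather than 1,2-addition (soft alkylcopper, Me3SiCl), mono-addition (enolate silylation) and attack on the face that carries the C9 oxygen, anti to the ester; that face is the one generally attacked in 4-oxygenated cyclohexa-2,5-dienones (smaller substituent, favourable electrostatics), and the cross-conjugated dienone with two σ-acceptors at C9 should be a better acceptor than a simple 3-methylcyclohexenone.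

Step 8
Reactants: 11 allyl (1R,6S)-6-(4-chloro-4-methylpentyl)-2,6-dimethyl-1,4-bis[(trimethylsilyl)oxy]cyclohexa-2,4-diene-1-carboxylate
Product: 14 allyl (5S,9R,10S)-9-hydroxy-6-oxodrim-7-en-11-oate (5α-H, 9α-OH, 10β-Me), via allyl 6-oxo-9α-[(trimethylsilyl)oxy]drim-7-en-11-oate (C5 epimers) 12 (not isolated), via allyl 9α-hydroxy-6-oxodrim-7-en-11-oate (C5 epimers) 13 (not isolated)
Conditions: TiCl4, CH2Cl2, −78 → −30 °C; 1 M HCl, THF, rt; then K2CO3 (cat.), allyl alcohol, rt
Reagents that add atoms: none
Why: Intramolecular Lewis-acid-mediated α-tert-alkylation of a silyl enol ether (SN1): TiCl4 ionises the tertiary chloride, the 2-siloxydiene attacks the C4 cation through C5 in a 6-(enolexo)-exo closure (the C4–C5 bond a polyene cyclisation forms first), acid removes the O9 silyl group, and base should equilibrate the epimerisable C5 to the trans-fused decalin.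

Step 9
Reactants: 14 allyl (5S,9R,10S)-9-hydroxy-6-oxodrim-7-en-11-oate
Product: 15 allyl (5S,6R,9R,10S)-6,9-dihydroxydrim-7-en-11-oate (6β-OH, 9α-OH)
Conditions: NaBH4, CeCl3·7H2O, MeOH, −40 °C
Reagents that add atoms: none
Why: Luche 1,2-reduction; hydride should add to the α-face of the C6 ketone because the β-face is covered by the axial C10 and C4β methyl groups, giving the axial 6β-alcohol.

Step 10
Reactants: 15 allyl (5S,6R,9R,10S)-6,9-dihydroxydrim-7-en-11-oate
Product: 16 allyl (5S,6R,9S,10S)-6,9-dihydroxy-12-oxodrim-7-en-11-oate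
Conditions: SeO2, 1,4-dioxane, 70 °C
Reagents that add atoms: selenium dioxide, O=[Se]=O
Why: Riley allylic oxidation (ene reaction, then [2,3]-shift) acts at the more substituted end of the C7=C8 alkene, where C12 is the only carbon bearing hydrogen, and should carry that primary position on to the aldehyde.

Step 11
Reactants: 17 (2E,4E,6E)-octa-2,4,6-trienoic acid
Product: 18 (2E,4E,6E)-octa-2,4,6-trienoyl chloride
Conditions: (COCl)2, DMF (cat.), CH2Cl2, 0 °C → rt; used crude
Reagents that add atoms: oxalyl chloride, O=C(Cl)C(=O)Cl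
Why: Acid chloride formation through the catalytic chloroiminium species under neutral conditions should keep the all-E triene intact.

Step 12
Reactants: 16 allyl (5S,6R,9S,10S)-6,9-dihydroxy-12-oxodrim-7-en-11-oate; 18 (2E,4E,6E)-octa-2,4,6-trienoyl chloride
Product: 19 allyl (5S,6R,9S,10S)-9-hydroxy-6-[(2E,4E,6E)-octa-2,4,6-trienoyloxy]-12-oxodrim-7-en-11-oate
Conditions: pyridine, DMAP (cat.), CH2Cl2, 0 °C → rt
Reagents that add atoms: none
Why: DMAP-catalysed acylation should select the secondary 6β-OH over the tertiary, ester-flanked 9α-OH, and C6 keeps its configuration because the C–O bond is not touched.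

Step 13
Reactants: 19 allyl (5S,6R,9S,10S)-9-hydroxy-6-[(2E,4E,6E)-octa-2,4,6-trienoyloxy]-12-oxodrim-7-en-11-oate
Product: 20 ustusoic acid B, (5S,6R,9S,10S)-9-hydroxy-6-[(2E,4E,6E)-octa-2,4,6-trienoyloxy]-12-oxodrim-7-en-11-oic acid
Conditions: Pd(PPh3)4 (5 mol %), N-methylaniline, THF, rt; dilute aq. citric acid wash
Reagents that add atoms: none
Why: Pd(0)-catalysed allyl transfer (Tsuji–Trost deallylation) to a weakly nucleophilic amine should cleave only the allyl ester via its π-allyl complex and leave the hindered secondary trienoate, the enal and the tertiary alcohol alone.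

**Compound list**

1 | 2,6-dimethylbenzoic acid | Cc1cccc(C)c1C(=O)O | starting material
2 | 2,6-dimethylcyclohexa-2,5-diene-1-carboxylic acid | CC1=CCC=C(C)C1C(=O)O | intermediate
3 | allyl 2,6-dimethylcyclohexa-2,5-diene-1-carboxylate | CC1=CCC=C(C)C1C(=O)OCC=C | intermediate
4 | potassium (allyloxy)(2,6-dimethylcyclohexa-2,5-dien-1-ylidene)methanolate (ester enolate of 3) | [K+].[O-]C(OCC=C)=C1C(C)=CCC=C1C | intermediate (not isolated)
5 | allyl 1-hydroxy-2,6-dimethylcyclohexa-2,5-diene-1-carboxylate | CC1=CCC=C(C)C1(O)C(=O)OCC=C | intermediate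
6 | allyl 2,6-dimethyl-1-[(trimethylsilyl)oxy]cyclohexa-2,5-diene-1-carboxylate | CC1=CCC=C(C)C1(O[Si](C)(C)C)C(=O)OCC=C | intermediate
7 | allyl 2,6-dimethyl-4-oxo-1-[(trimethylsilyl)oxy]cyclohexa-2,5-diene-1-carboxylate (achiral) | CC1=CC(=O)C=C(C)C1(O[Si](C)(C)C)C(=O)OCC=C | intermediate
8 | 2-methylpent-4-en-2-ol | CC(C)(O)CC=C | starting material
9 | 4-chloro-4-methylpent-1-ene | CC(C)(Cl)CC=C | intermediate
10 | chlorobis(cyclopentadienyl)(4-chloro-4-methylpentyl)zirconium | CC(C)(Cl)CCC[Zr](Cl)(C1C=CC=C1)C1C=CC=C1 | intermediate (not isolated)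
11 | allyl (1R,6S)-6-(4-chloro-4-methylpentyl)-2,6-dimethyl-1,4-bis[(trimethylsilyl)oxy]cyclohexa-2,4-diene-1-carboxylate | C=CCOC(=O)[C@@]1(O[Si](C)(C)C)C(C)=CC(O[Si](C)(C)C)=C[C@]1(C)CCCC(C)(C)Cl | intermediate
12 | allyl 6-oxo-9α-[(trimethylsilyl)oxy]drim-7-en-11-oate, C5 epimers | O=C1C=C(C)[C@](O[Si](C)(C)C)(C(=O)OCC=C)[C@@]2(C)CCCC(C)(C)C12 | intermediate (not isolated)
13 | allyl 9α-hydroxy-6-oxodrim-7-en-11-oate, C5 epimers | O=C1C=C(C)[C@](O)(C(=O)OCC=C)[C@@]2(C)CCCC(C)(C)C12 | intermediate (not isolated)
14 | allyl (5S,9R,10S)-9-hydroxy-6-oxodrim-7-en-11-oate | O=C1C=C(C)[C@](O)(C(=O)OCC=C)[C@@]2(C)CCCC(C)(C)[C@H]12 | intermediate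
15 | allyl (5S,6R,9R,10S)-6,9-dihydroxydrim-7-en-11-oate | O[C@@H]1C=C(C)[C@](O)(C(=O)OCC=C)[C@@]2(C)CCCC(C)(C)[C@H]12 | intermediate
16 | allyl (5S,6R,9S,10S)-6,9-dihydroxy-12-oxodrim-7-en-11-oate | O[C@@H]1C=C(C=O)[C@](O)(C(=O)OCC=C)[C@@]2(C)CCCC(C)(C)[C@H]12 | intermediate
17 | (2E,4E,6E)-octa-2,4,6-trienoic acid | C/C=C/C=C/C=C/C(=O)O | starting material
18 | (2E,4E,6E)-octa-2,4,6-trienoyl chloride | C/C=C/C=C/C=C/C(=O)Cl | intermediate
19 | allyl (5S,6R,9S,10S)-9-hydroxy-6-[(2E,4E,6E)-octa-2,4,6-trienoyloxy]-12-oxodrim-7-en-11-oate | C/C=C/C=C/C=C/C(=O)O[C@@H]1C=C(C=O)[C@](O)(C(=O)OCC=C)[C@@]2(C)CCCC(C)(C)[C@H]12 | intermediate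
20 | ustusoic acid B | C/C=C/C=C/C=C/C(=O)O[C@@H]1C=C(C=O)[C@](O)(C(=O)O)[C@@]2(C)CCCC(C)(C)[C@H]12 | target

**Step count and risks**

Total step count: 13. Longest linear sequence: 11 (steps 1–5, 7–10, 12, 13).

Step 7 (the labelled step). The alkylcopper may fail to add at a β-carbon flanked by the fully substituted C9, leading to slow turnover or 1,2-addition. The facial bias of the quinol may be weaker with an ester instead of an alkyl group on C9, giving the wrong C9/C10 relation. The ligand may also discriminate the two enantiotopic enone arms poorly.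

The fallback replaces catalyst control by intramolecular delivery and a resolution. It sets out from 7. The silyl ether is removed (Bu4NF/AcOH, THF) to give the free quinol allyl 1-hydroxy-2,6-dimethyl-4-oxocyclohexa-2,5-diene-1-carboxylate F1. This is treated at −78 → 0 °C with an excess of (4-methylpent-3-en-1-yl)magnesium bromide F2, made from commercial 5-bromo-2-methylpent-2-ene and Mg. The first equivalent forms the magnesium alkoxide, which should then deliver the alkyl group to the adjacent β-carbon on its own face (alkoxide-directed conjugate addition, known for 4-hydroxycyclohexadienones). This should give racemic allyl (1S,6S)-1-hydroxy-2,6-dimethyl-6-(4-methylpent-3-en-1-yl)-4-oxocyclohex-2-ene-1-carboxylate F3 with hydroxyl and side chain cis. Preparative chromatography on a chiral stationary phase gives the (1S,6S) enantiomer F4. Markovnikov addition of HCl (CH2Cl2, 0 °C) gives allyl (1S,6S)-6-(4-chloro-4-methylpentyl)-1-hydroxy-2,6-dimethyl-4-oxocyclohex-2-ene-1-carboxylate F5. LDA (2.2 equiv)/Me3SiCl at −78 °C silylates the alkoxide and the kinetic C5 enolate, and the route is rejoined at 11.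

Step 8. After ionisation, loss of a proton from the tertiary cation or capture by the C9 silyloxy oxygen (seven-membered ether) may outrun C–C bond formation at C5, which lies between two quaternary carbons. Equilibration at C5 may also stop short of the trans-fused isomer.

The fallback gives up the ionisation of a chloride in front of a preformed enol silane. It uses a proton-initiated cation–olefin cyclisation terminated by the ketone enol, a reversible manifold in which alkene isomers re-enter the cation and only the C–C bonded ketone is a sink. It sets out from 7. Step 7 is run with chlorobis(cyclopentadienyl)(4-methylpent-3-en-1-yl)zirconium F6, from commercial 4-methylpenta-1,3-diene and Cp2Zr(H)Cl. This should give allyl (1R,6S)-2,6-dimethyl-6-(4-methylpent-3-en-1-yl)-1,4-bis[(trimethylsilyl)oxy]cyclohexa-2,4-diene-1-carboxylate F7. Dilute HCl in THF hydrolyses both silyl groups to the alkenyl hydroxy ketone F4 defined above. SnCl4 in CH2Cl2 (or ClSO3H in 2-nitropropane) at −78 → 0 °C then closes ring A through the enol. Base equilibration as in step 8 rejoins the route at 14.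

Step 10. The ene step may be slow on an alkene flanked by two oxygenated carbons, and the secondary allylic 6-OH may be oxidised back to the enone or the product oxidised further.

The fallback functionalises C12 through the enone instead, by radical substitution and redox adjustment. It sets out from 14. Radical γ-bromination of the enone methyl group (NBS, dibenzoyl peroxide cat., PhCF3, 80 °C) gives allyl 12-bromo-9α-hydroxy-6-oxodrim-7-en-11-oate F8. Ag2CO3 in aqueous acetone gives allyl 9α,12-dihydroxy-6-oxodrim-7-en-11-oate F9. Luche reduction as in step 9 gives allyl 6β,9α,12-trihydroxydrim-7-en-11-oate F10. TEMPO/PhI(OAc)2 oxidises only the primary allylic alcohol and rejoins the route at 16.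

**Further compounds**

F1 | step 7 | allyl 1-hydroxy-2,6-dimethyl-4-oxocyclohexa-2,5-diene-1-carboxylate | C=CCOC(=O)C1(O)C(C)=CC(=O)C=C1C
F2 | step 7 | (4-methylpent-3-en-1-yl)magnesium bromide | CC(C)=CCC[Mg]Br
F3 | step 7 | rac-allyl (1S,6S)-1-hydroxy-2,6-dimethyl-6-(4-methylpent-3-en-1-yl)-4-oxocyclohex-2-ene-1-carboxylate | C=CCOC(=O)[C@@]1(O)C(C)=CC(=O)C[C@]1(C)CCC=C(C)C.C=CCOC(=O)[C@]1(O)C(C)=CC(=O)C[C@@]1(C)CCC=C(C)C
F4 | step 7 | allyl (1S,6S)-1-hydroxy-2,6-dimethyl-6-(4-methylpent-3-en-1-yl)-4-oxocyclohex-2-ene-1-carboxylate | C=CCOC(=O)[C@@]1(O)C(C)=CC(=O)C[C@]1(C)CCC=C(C)C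
F5 | step 7 | allyl (1S,6S)-6-(4-chloro-4-methylpentyl)-1-hydroxy-2,6-dimethyl-4-oxocyclohex-2-ene-1-carboxylate | C=CCOC(=O)[C@@]1(O)C(C)=CC(=O)C[C@]1(C)CCCC(C)(C)Cl
F6 | step 8 | chlorobis(cyclopentadienyl)(4-methylpent-3-en-1-yl)zirconium | CC(C)=CCC[Zr](Cl)(C1C=CC=C1)C1C=CC=C1
F7 | step 8 | allyl (1R,6S)-2,6-dimethyl-6-(4-methylpent-3-en-1-yl)-1,4-bis[(trimethylsilyl)oxy]cyclohexa-2,4-diene-1-carboxylate | C=CCOC(=O)[C@@]1(O[Si](C)(C)C)C(C)=CC(O[Si](C)(C)C)=C[C@]1(C)CCC=C(C)C
F8 | step 10 | allyl 12-bromo-9α-hydroxy-6-oxodrim-7-en-11-oate | O=C1C=C(CBr)[C@](O)(C(=O)OCC=C)[C@@]2(C)CCCC(C)(C)[C@H]12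
F9 | step 10 | allyl 9α,12-dihydroxy-6-oxodrim-7-en-11-oate | O=C1C=C(CO)[C@](O)(C(=O)OCC=C)[C@@]2(C)CCCC(C)(C)[C@H]12
F10 | step 10 | allyl 6β,9α,12-trihydroxydrim-7-en-11-oate | O[C@@H]1C=C(CO)[C@](O)(C(=O)OCC=C)[C@@]2(C)CCCC(C)(C)[C@H]12
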